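Start from the alpha run: X reads 21.2% and 21.4% from 3.00 min to 4.00 min while E falls on, so within the scatter X stands near its peak there.

all flasks: E 0.14 M

| charge | D | remark | time |
|---|---|---|---|
| zeta | 0.059 M | run made earlier |  |
| alpha | 0.11 M | run made earlier |  |
| beta | 0.17 M | run made earlier |  |
| larch | 0.168 M |  | 6.0 min |
| alder | 0.0700 M |  | 6.0 min |

- zeta (time / min: X / %, E / %): 0.500: 4.7, 94.2; 1.33: 11.4, 86.7; 2.50: 14.8, 78.1; 4.00: 18.0, 69.5
- alpha (time / min: X / %, E / %): 1.00: 14.3, 81.1; 2.00: 20.3, 67.4; 3.00: 21.2, 58.7; 4.00: 21.4, 51.7
- beta (time / min: X / %, E / %): 0.500: 12.0, 84.1; 1.33: 20.0, 66.3; 2.50: 22.9, 48.8; 4.00: 20.4, 34.1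

(readings scatter by 0.5 percentage points)

- the earlier runs were read with a standard deviation of 0.5 percentage points
- steps thought possible: E + D -> Z + X; X + D -> Z + J; Z + E -> G

- which of these holds the largest part of the E at the end of larch (J / X / E)
- which of these holds the largest part of the E at the end of alder (J / X / E)
- amount of X at the end of alder, in percent of the E charged

1. Write the balance of X. E + D -> Z + X makes it in proportion to [E][D]; X + D -> Z + J uses it in proportion to [X][D]. [D] cancels from the ratio of the two.
2. Read the alpha peak. Its last reading, with the scatter of both numbers, gives 2.42 as my estimate of κ, the selectivity factor: the [E]/[X] at which X is made as fast as it is used. X climbs while [E]/[X] stands above κ, so [E]/κ is a ceiling for rising X.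
3. Take the first extreme for alder: switch the second step off in thought. X then reaches at most the D charge, 50.0% of the E.
4. Take the second extreme: let X ride its ceiling. With [E] between the last readings of alpha and zeta, X lies between 21.4% and 28.8%.
5. Place the real flask. Zeta ends at 18.0%, under its ceiling; alpha ends on its ceiling. Alder's D lies between theirs, and a straight line in D between those readings at 4.00 min gives 18.7%. Alder runs on to 6.0 min, so I reckon X between that figure and alpha's 21.4%.
6. Hear the forecast: J for larch, E for alder, X 20% (17.5% to 22.5%), since alder “lies just above zeta”.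

Alder gives X 19.9%, with E holding the most there and J in larch. At 6.00 min, X in alder is still made 1.27 times as fast as it is used, each step taken net. Apply κ as read: [E]/[X] in alder stands at 2.83, above 2.42, the side on which X still climbs.

    E + D → Z + X (k = 0.0340 L mol⁻¹ s⁻¹)
    X + D → Z + J (k = 0.0760 L mol⁻¹ s⁻¹)
    Z + E → G (k = 0.0170 L mol⁻¹ s⁻¹)

Now take the neighbour with 0.18 M of D, close to beta's charge. Beta's last reading gives [E]/[X] = 1.67, under κ, so expect X past its peak and below 20.4% at 6.0 min. The neighbour gives X 17.4% and E 21.4%.

The earlier runs and the new flask were generated by integration with made-up constants, noise included.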